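Commercial pristimerin supplies both halves. For the aromatic half its arene is excised, leaving a C/D/E tricycle with C8'–CH2CH2– and C9' handles; a new phenol ring is attached at C6' and a 9'-exo-methylene installed. Oxidation to the o-quinone and hetero-Diels–Alder addition to pristimerin then builds the benzodioxane, and ring B' (C5', C6', C7', C8', C9', C10') is closed last by a cobalt-hydride radical–polar crossover hydroarylation forming C9'–C10'. This step exploits that C10' is para to dioxane oxygen O3' and the only free position ortho to C5', while the axial 14'β-methyl directs α-attack at C9', so one operation sets the quaternary centre and the trans B/C fusion.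

Key step: step 10

Remark: pristimerin is taken as a purchasable compound. Friedelane numbering is used; unprimed locants belong to the upper (quinone-methide-derived) half, primed locants to the lower (aromatic) half and to every fragment that ends up in it.

Step 1
Reactants: 1 pristimerin
Product: 3 pristimerol 2',3'-di-O-methyl ether, via pristimerol 2 (not isolated)
Conditions: NaBH4, MeOH/THF, 0 °C; then K2CO3, MeI, DMF, rt, under Ar
Reagents that add atoms: iodomethane, CI
Why: 1,6-hydride addition at C6' of the quinone methide aromatizes ring A to the catechol, which is capped at once by Williamson O-methylation so that it cannot re-oxidize; no stereocentre is touched.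

Step 2
Reactants: 3 pristimerol 2',3'-di-O-methyl ether
Product: 4 7',8'-dihydropristimerol 2',3'-di-O-methyl ether (8'α-H)
Conditions: Mn(dpm)3 (cat.), PhSiH3, t-BuOOH, i-PrOH, rt
Reagents that add atoms: none
Why: metal-hydride hydrogen-atom-transfer hydrogenation of the hindered trisubstituted 7',8'-alkene; H adds to C7' and the tertiary C8' radical should take up hydrogen on the α face, away from the flanking β-methyls C25' and C26', which gives the trans B/C fusion, also the more stable epimer.

Step 3
Reactants: 4 7',8'-dihydropristimerol 2',3'-di-O-methyl ether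
Product: 5 ring-A-excised C/D/E diacid
Conditions: RuCl3·xH2O (cat.), NaIO4, CCl4/MeCN/H2O, rt
Reagents that add atoms: sodium periodate, [Na+].[O-]I(=O)(=O)=O; water, O
Why: RuO4 oxidative degradation of the electron-rich dimethoxyarene removes C1'–C4' and leaves the two ring-fusion carbons as carboxyl groups (one on quaternary C9', one at the end of the C7'–C6' chain); C8' and C9' cannot epimerize.

Step 4
Reactants: 5 ring-A-excised C/D/E diacid
Product: 6 mono N-acyloxyphthalimide (chain carboxyl activated, C9' CO2H free)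
Conditions: N-hydroxyphthalimide, DIC, DMAP (cat.), CH2Cl2, 0 °C to rt
Reagents that add atoms: N-hydroxyphthalimide, ON1C(=O)c2ccccc2C1=O
Why: carbodiimide (Steglich-type) esterification should select the unhindered primary acid over the neopentyl tertiary acid on C9'; no stereocentre is involved.

Step 5
Reactants: 7 3-bromo-2-methylphenol
Product: 8 (3-bromo-2-methylphenoxy)(tert-butyl)dimethylsilane
Conditions: TBSCl, imidazole, DMF, rt
Reagents that add atoms: tert-butyldimethylsilyl chloride, CC(C)(C)[Si](C)(C)Cl
Why: silyl ether formation masks the phenol for the organometallic step; the phenol oxygen is the later O3'.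

Step 6
Reactants: 6 mono N-acyloxyphthalimide; 8 aryl bromide TBS ether
Product: 11 arylethyl C9' acid, via aryllithium 9 (not isolated), via arylzinc chloride 10 (not isolated)
Conditions: 8, n-BuLi, THF, −78 °C; ZnCl2, −78 °C to rt; then 6 (0.33 equiv), NiCl2·glyme (cat.), 4,4'-di-tert-butyl-2,2'-bipyridine (cat.), THF/DMF, rt
Reagents that add atoms: none
Why: nickel-catalysed decarboxylative Negishi-type coupling of the redox-active ester; loss of CO2 gives the primary C6' radical, which is captured by aryl–nickel to form the C5'–C6' bond, while the first equivalent of 10 is spent in deprotonating the hindered C9' acid, which otherwise stays out of the reaction.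

Step 7
Reactants: 11 arylethyl C9' acid
Product: 12 9'-exo-methylene TBS ether
Conditions: 9-mesitylacridine (cat.), Co(dmgH)2(py)Cl (cat.), CH2Cl2, 400 nm LED, rt
Reagents that add atoms: none
Why: photocatalytic dehydrodecarboxylation; the excited acridine oxidizes the hydrogen-bonded acid by proton-coupled electron transfer, CO2 is lost, and the cobaloxime removes a β-hydrogen from the tertiary C9' radical, preferentially from the unhindered C25' methyl, to give the exocyclic alkene with release of H2, C8' being untouched.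

Step 8
Reactants: 12 9'-exo-methylene TBS ether
Product: 13 9'-exo-methylene phenol (3'-OH)
Conditions: TBAF, THF, 0 °C
Reagents that add atoms: none
Why: fluoride desilylation of the aryl silyl ether under conditions that leave the alkene, the hindered methyl ester and C8' untouched.

Step 9
Reactants: 13 9'-exo-methylene phenol; 1 pristimerin
Product: 15 seco dimer, via seco-o-quinone 14 (not isolated)
Conditions: IBX, DMF, rt; then 1, CH2Cl2/DMF, rt, dark
Reagents that add atoms: 2-iodoxybenzoic acid (IBX), O=C1OI(=O)(O)c2ccccc12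
Why: IBX ortho-oxygenation of the phenol (only C2' is free) gives the o-quinone, whose O=C–C=O unit adds across the enolic C3=C4 bond of 1 in an inverse-electron-demand hetero-Diels–Alder reaction; suprafacial addition on the α face of ring A, away from the 9β-methyl, sets C3 (β-OH) and C4 (β-Me) together, and the orientation O2' to C3, O3' to C4 is the one required.

Step 10
Reactants: 15 seco dimer
Product: 16 target dimer
Conditions: N,N'-bis(3,5-di-tert-butylsalicylidene)-1,2-cyclohexanediaminocobalt (C36H52CoN2O2, divalent cobalt, cat.), N-fluoro-2,4,6-trimethylpyridinium triflate, (Me2SiH)2O, PhCF3, rt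
Reagents that add atoms: none
Why: The cobalt hydride formed from the salen complex, the N-fluoropyridinium oxidant and the silane transfers a hydrogen atom to the exocyclic CH2 (which becomes the C25' methyl); the tertiary C9' radical is captured by cobalt, oxidized to a carbocation equivalent and attacked by the arene at C10', and loss of the proton restores the aromatic ring. The closest known reaction type is the cobalt-catalysed radical–polar crossover (Mukaiyama-type) intramolecular hydroarylation of unactivated 1,1-disubstituted alkenes, a Markovnikov Friedel–Crafts alkylation under non-acidic conditions. Ring B' closes in a 6-exo mode with respect to the alkene (C9' inside, C25' outside the new ring), and it is the only ring formed. The new quaternary stereocentre C9' is controlled by the substrate: axial bond formation on the β face is blocked by the syn-axial 14'β-methyl (C26'), so C10' enters equatorially on the α face, C25' ends β, and the B/C fusion is trans to the existing 8'α-H. The step needs site selectivity on the arene, secured because C10' is the only free position ortho to C5' (C4' carries the methyl) and is para to O3'. It also needs chemoselectivity for the unhindered 1,1-disubstituted alkene over the trisubstituted, conjugated alkenes of the upper half, which are each flanked by a quaternary carbon (C4, C9, C14) and should react far more slowly with the bulky cobalt hydride.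

Compound list
1 | pristimerin: methyl 3-hydroxy-2-oxo-24-norfriedela-1(10),3,5,7-tetraen-29-oate (9β-Me, 13α-Me, 14β-Me, 17β-Me, 18β-H, 20α-CO2Me) | COC(=O)[C@]1(C)CC[C@]2(C)CC[C@]3(C)C4=CC=C5C(=CC(=O)C(O)=C5C)[C@]4(C)CC[C@@]3(C)[C@@H]2C1 | starting material
2 | pristimerol: aromatic ring A with 2',3'-diol, 7',8'-ene, other centres as in 1 | Oc1cc2c(c(C)c1O)CC=C1[C@@]2(C)CC[C@@]3(C)[C@@H]4C[C@](C)(C(=O)OC)CC[C@]4(C)CC[C@]13C | intermediate (not isolated)
3 | pristimerol 2',3'-di-O-methyl ether | COc1cc2c(c(C)c1OC)CC=C1[C@@]2(C)CC[C@@]3(C)[C@@H]4C[C@](C)(C(=O)OC)CC[C@]4(C)CC[C@]13C | intermediate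
4 | 7',8'-dihydropristimerol 2',3'-di-O-methyl ether (8'α-H, trans B/C) | COc1cc2c(c(C)c1OC)CC[C@H]1[C@@]2(C)CC[C@@]3(C)[C@@H]4C[C@](C)(C(=O)OC)CC[C@]4(C)CC[C@]13C | intermediate
5 | ring-A-excised C/D/E diacid: C9' carries β-CH3 and α-CO2H, C8' (α-H) carries CH2CH2CO2H; 13'α-Me, 14'β-Me, 17'β-Me, 18'β-H, 20'α-CO2Me | OC(=O)CC[C@H]1[C@@](C(=O)O)(C)CC[C@@]2(C)[C@@H]3C[C@](C)(C(=O)OC)CC[C@]3(C)CC[C@]12C | intermediate
6 | mono N-acyloxyphthalimide of 5 at the chain carboxyl (C9' CO2H free) | O=C1c2ccccc2C(=O)N1OC(=O)CC[C@H]1[C@@](C(=O)O)(C)CC[C@@]2(C)[C@@H]3C[C@](C)(C(=O)OC)CC[C@]3(C)CC[C@]12C | intermediate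
7 | 3-bromo-2-methylphenol | Cc1c(O)cccc1Br | starting material
8 | (3-bromo-2-methylphenoxy)(tert-butyl)dimethylsilane | Cc1c(O[Si](C)(C)C(C)(C)C)cccc1Br | intermediate
9 | [3-(tert-butyldimethylsilyloxy)-2-methylphenyl]lithium | [Li]c1cccc(O[Si](C)(C)C(C)(C)C)c1C | intermediate (not isolated)
10 | [3-(tert-butyldimethylsilyloxy)-2-methylphenyl]zinc chloride | Cl[Zn]c1cccc(O[Si](C)(C)C(C)(C)C)c1C | intermediate (not isolated)
11 | arylethyl C9' acid: C8' (α-H) carries CH2CH2–aryl (aryl = 3-TBSO-2-methylphenyl bonded through C5'), C9' carries β-CH3 and α-CO2H | Cc1c(O[Si](C)(C)C(C)(C)C)cccc1CC[C@H]1[C@@](C(=O)O)(C)CC[C@@]2(C)[C@@H]3C[C@](C)(C(=O)OC)CC[C@]3(C)CC[C@]12C | intermediate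
12 | 9'-exo-methylene TBS ether (C9'=C25'H2, 8'α-H) | Cc1c(O[Si](C)(C)C(C)(C)C)cccc1CC[C@H]1C(=C)CC[C@@]2(C)[C@@H]3C[C@](C)(C(=O)OC)CC[C@]3(C)CC[C@]12C | intermediate
13 | 9'-exo-methylene phenol (3'-OH, 4'-Me, C5' chain) | Cc1c(O)cccc1CC[C@H]1C(=C)CC[C@@]2(C)[C@@H]3C[C@](C)(C(=O)OC)CC[C@]3(C)CC[C@]12C | intermediate
14 | seco-o-quinone (2',3'-dione, 4'-Me, C5' chain, 9'-exo-methylene) | CC1=C(CC[C@H]2C(=C)CC[C@@]3(C)[C@@H]4C[C@](C)(C(=O)OC)CC[C@]4(C)CC[C@]23C)C=CC(=O)C1=O | intermediate (not isolated)
15 | seco dimer: benzodioxane hemiketal with O2'–C3 and O3'–C4 on the α face (3β-OH, 4β-Me), C10'–H, 9'-exo-methylene | COC(=O)[C@]1(C)CC[C@]2(C)CC[C@]3(C)C4=CC=C5C(=CC(=O)[C@@]6(O)Oc7ccc(c(C)c7O[C@@]56C)CC[C@H]5C(=C)CC[C@@]6(C)[C@@H]7C[C@](C)(C(=O)OC)CC[C@]7(C)CC[C@]56C)[C@]4(C)CC[C@@]3(C)[C@@H]2C1 | intermediate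
16 | target dimer (CNP0154412.1) | COC(=O)[C@]1(C)CC[C@]2(C)CC[C@]3(C)C4=CC=C5C(=CC(=O)[C@@]6(O)Oc7cc8c(c(C)c7O[C@@]56C)CC[C@H]5[C@@]8(C)CC[C@@]6(C)[C@@H]7C[C@](C)(C(=O)OC)CC[C@]7(C)CC[C@]56C)[C@]4(C)CC[C@@]3(C)[C@@H]2C1 | target

Total step count: 10. Longest linear sequence: 9 steps (steps 1, 2, 3, 4, 6, 7, 8, 9, 10 from pristimerin).

Steps most likely to fail

Step 9, orientation of the cycloaddition. The two quinone oxygens differ little (O3' is flanked by the C4' methyl, O2' by hydrogen), so the required orientation may not dominate and the regioisomers would have to be separated. Addition on the β face and tautomerization of the o-quinone to its p-quinone methide before capture are further losses. The fallback sets out from 13 and 1 and comes back at 15, making the two C–O bonds one after the other. The o-quinone 14 is reduced in the same flask with Na2S2O4 to the seco catechol F1. The unhindered 2'-OH is then silylated with TBSCl and imidazole to the mono-TBS ether F2, which leaves only the 3'-OH free. Oxidative α-aryloxylation of the enol of 1 with PhI(OAc)2 in the presence of F2 (umpolung of C4, attack away from the 9β-methyl) should give the C4 aryl ether 2,3-dione F3. TBAF then frees the 2'-OH, which closes the hemiketal on the C3 ketone to give 15.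

Step 10, chemoselectivity of hydrogen-atom transfer. The cobalt hydride may attack the trienone of the upper half, or fluoride may capture the C9' cation before the arene does. The fallback sets out from 12 and comes back at 16; it abandons hydride transfer in the presence of the trienone. Mukaiyama hydration of 12 (Co(acac)2, O2, PhSiH3) puts the oxygen on C9' before the union and gives the tertiary alcohol TBS ether F4, either C9' epimer serving. TBAF gives the phenol F5, and IBX gives the hydroxy o-quinone F6, which adds to 1 as in step 9 to give the hydroxy seco dimer F7. Ring B' is then closed last by ionization of the tertiary alcohol with catalytic Bi(OTf)3 in hexafluoroisopropanol/CH2Cl2 at 0 °C, a dehydrative Friedel–Crafts alkylation with the same stereochemical control at C9'.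

Step 2, facial selectivity of hydrogen delivery at C8' and slow reaction of an alkene flanked by two quaternary carbons. The fallback sets out from 3 and comes back at 4; it sets C8' by protonation under thermodynamic control. Benzylic-allylic oxidation of 3 at C6' (CrO3, 3,5-dimethylpyrazole, CH2Cl2) gives the 6'-oxo enone F8. Dissolving-metal reduction (Li, NH3, t-BuOH, −78 °C) should give the trans-fused 7',8'-dihydro-6'-ketone F9. Hydrogenolysis of the aryl ketone (H2, Pd/C, AcOH, cat. HClO4) then returns 4.

Further compounds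
F1 | step 9 | seco catechol (2',3'-diol, 9'-exo-methylene) | Cc1c(O)c(O)ccc1CC[C@H]1C(=C)CC[C@@]2(C)[C@@H]3C[C@](C)(C(=O)OC)CC[C@]3(C)CC[C@]12C
F2 | step 9 | seco catechol 2'-O-TBS ether (3'-OH free) | Cc1c(O)c(O[Si](C)(C)C(C)(C)C)ccc1CC[C@H]1C(=C)CC[C@@]2(C)[C@@H]3C[C@](C)(C(=O)OC)CC[C@]3(C)CC[C@]12C
F3 | step 9 | C4 aryl ether 2,3-dione of the upper half (4α-O3', 4β-Me, 2'-OTBS) | COC(=O)[C@]1(C)CC[C@]2(C)CC[C@]3(C)C4=CC=C5C(=CC(=O)C(=O)[C@@]5(C)Oc5c(C)c(CC[C@H]6C(=C)CC[C@@]7(C)[C@@H]8C[C@](C)(C(=O)OC)CC[C@]8(C)CC[C@]67C)ccc5O[Si](C)(C)C(C)(C)C)[C@]4(C)CC[C@@]3(C)[C@@H]2C1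
F4 | step 10 | 9'-hydroxy-9'-methyl TBS ether (C9' configuration immaterial) | Cc1c(O[Si](C)(C)C(C)(C)C)cccc1CC[C@H]1C(C)(O)CC[C@@]2(C)[C@@H]3C[C@](C)(C(=O)OC)CC[C@]3(C)CC[C@]12C
F5 | step 10 | 9'-hydroxy-9'-methyl phenol | Cc1c(O)cccc1CC[C@H]1C(C)(O)CC[C@@]2(C)[C@@H]3C[C@](C)(C(=O)OC)CC[C@]3(C)CC[C@]12C
F6 | step 10 | 9'-hydroxy seco-o-quinone | CC1=C(CC[C@H]2C(C)(O)CC[C@@]3(C)[C@@H]4C[C@](C)(C(=O)OC)CC[C@]4(C)CC[C@]23C)C=CC(=O)C1=O
F7 | step 10 | 9'-hydroxy seco dimer | COC(=O)[C@]1(C)CC[C@]2(C)CC[C@]3(C)C4=CC=C5C(=CC(=O)[C@@]6(O)Oc7ccc(c(C)c7O[C@@]56C)CC[C@H]5C(C)(O)CC[C@@]6(C)[C@@H]7C[C@](C)(C(=O)OC)CC[C@]7(C)CC[C@]56C)[C@]4(C)CC[C@@]3(C)[C@@H]2C1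
F8 | step 2 | 6'-oxopristimerol 2',3'-di-O-methyl ether (7',8'-ene) | COc1cc2c(c(C)c1OC)C(=O)C=C1[C@@]2(C)CC[C@@]3(C)[C@@H]4C[C@](C)(C(=O)OC)CC[C@]4(C)CC[C@]13C
F9 | step 2 | 7',8'-dihydro-6'-oxopristimerol 2',3'-di-O-methyl ether (8'α-H) | COc1cc2c(c(C)c1OC)C(=O)C[C@H]1[C@@]2(C)CC[C@@]3(C)[C@@H]4C[C@](C)(C(=O)OC)CC[C@]4(C)CC[C@]13C
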